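**Plan**

1. Numbering used below (cedrane-type): C1 quaternary ring-fusion carbon, C2 CH–CHO, C3/C4 CH2, C5 ring-fusion CH, C6 C(CH3)(CH2OH), C7 bridgehead CH, C8 C(CO2H)=, C9 =CH, C10 CH–O-acyl, C11 bridge CH2, C12 CHO, C13 CH2OH, C14 CH3, C15 CO2H; ring A = C1–C5, ring B = C1/C5/C6/C7/C11, ring C = C1/C10/C9/C8/C7/C11.
2. Retrosynthesis: cut the C10–O fatty ester; then C8–C15 (carbonylation) and C2–C12 (Wittig); then C8–C9 of ring C (retro-Claisen, which re-closes a C13–O–C8 γ-lactone); then both ring B bonds to ring A, C11–C1 and C5–C6, giving 2-acetylcyclopent-2-enone and a lactone-embedded three-carbon dipole.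
3. Forward: ring A is bought; ring B and a temporary γ-lactone ring arise in one [3+2] annulation; ring C is closed by an intramolecular Claisen condensation that opens the lactone; C12 and C15 are then added, C10 is reduced, the (Z)-hydroxy acid chain (Wittig) is attached and all masks fall in one acid step.
4. Enabling feature: in ring B the unit C11–C7–C6 is an allyl unit whose central carbon C7 carries C8, a latent carbonyl, so it can be a 2-acylallyl 1,3-dipole (phosphorus ylide of a Morita–Baylis–Hillman carbonate); the partner bond C1–C5 of ring A is flanked by C2 and C10, both usable as ketones, so it can be a doubly activated alkene.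
5. Stereochemistry: absolute configuration from the chiral phosphine in the annulation; C1/C5/C6 from cis ring fusion and exo approach; C7 from the cis-fused lactone; C10 from hydride attack on the face of the C11 bridge; C2 by thermodynamic control; the (Z)-alkene from a salt-free Wittig reaction.

Key step: step 5

Assumption: the sense of induction of the chiral phosphine in step 5 cannot be predicted with certainty; the catalyst antipode that gives 10 as drawn is to be used.

**Step 1**
Reactants: 1 methyl acrylate; 2 methyl pyruvate
Product: 3 dimethyl 2-hydroxy-2-methyl-3-methylidenebutanedioate (racemic)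
Conditions: DABCO (20 mol%), neat, rt
Reagents that add atoms: none
Why: Morita–Baylis–Hillman reaction, in which the ammonium enolate of the acrylate adds to the activated ketone of the α-keto ester; the carbinol center is formed racemic and is erased in step 5.

**Step 2**
Reactants: 3 dimethyl 2-hydroxy-2-methyl-3-methylidenebutanedioate
Product: 5 hydroxy methylidene lactone (4-hydroxy-4-methyl-3-methylideneoxolan-2-one), via diol ester 4 (not isolated)
Conditions: BH3·SMe2 (1.05 equiv), NaBH4 (5 mol%), THF, 0 °C → rt; MeOH; then TsOH (cat.), CH2Cl2, rt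
Reagents that add atoms: none
Why: Hydroxyl-directed borane reduction should take the ester next to the hydroxyl group (five-membered alkoxyborane chelate) and spare the acrylate ester, and the freed primary alcohol then lactonises onto the acrylate ester (5-exo-trig transesterification).

**Step 3**
Reactants: 5 hydroxy methylidene lactone
Product: 6 tert-butyl (3-methyl-4-methylidene-5-oxooxolan-3-yl) carbonate
Conditions: Boc2O, DMAP (10 mol%), CH2Cl2, 0 °C → rt
Reagents that add atoms: di-tert-butyl dicarbonate, CC(C)(C)OC(=O)OC(=O)OC(C)(C)C
Why: DMAP-catalysed acylation of the tertiary allylic alcohol gives the Morita–Baylis–Hillman carbonate, whose leaving group later supplies tert-butoxide as the internal base.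

**Step 4**
Reactants: 7 2-acetylcyclopentan-1-one
Product: 9 2-acetylcyclopent-2-en-1-one, via selenide 8 (not isolated)
Conditions: PhSeCl, pyridine, CH2Cl2, 0 °C; then 30% H2O2, 0 °C; cold aqueous work-up, short silica plug, used at once
Reagents that add atoms: none
Why: α-Selenenylation of the 1,3-diketone at its central carbon followed by selenoxide syn-elimination towards the ring CH2 should give the doubly activated enone, which is used immediately because it tautomerises and dimerises on standing.

**Step 5**
Reactants: 6 tert-butyl (3-methyl-4-methylidene-5-oxooxolan-3-yl) carbonate; 9 2-acetylcyclopent-2-en-1-one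
Product: 10 tricyclic acetyl keto butenolide
Conditions: Ph-BPE (10 mol%, the antipode that gives 10 as drawn), 4 Å MS, toluene, −20 °C → rt, slow addition of 9
Reagents that add atoms: none
Why: Proposed new method: the phosphine adds to the exocyclic methylene of 6 (SN2'), tert-butyl carbonate leaves and gives CO2 and tert-butoxide, which deprotonates the 3-(phosphoniomethyl)butenolide to an allylic phosphorus ylide; its γ-carbon C6 adds to the β-carbon C5 of 9, the 1,3-diketone enolate closes through C1 onto the vinylphosphonium carbon C11, and β-elimination returns the phosphine and leaves the C7=C11 double bond. The closest known reaction type is the Lu phosphine-catalysed [3+2] annulation of Morita–Baylis–Hillman carbonates with alkylidene 1,3-dicarbonyl compounds, including ketone-derived tertiary carbonates that form a quaternary γ-carbon; new here are the non-stabilised dialkyl γ-carbon and the lactone-embedded ylide. Ring B is closed by an intermolecular Michael addition followed by a 5-endo-trig addition of the enolate to the vinylphosphonium unit, and its fusion to ring A can only be cis. C1 and C5 are therefore fixed cis by the ring closure, C6 by exo approach of the planar ylide, which keeps the lactone ring over the flat acetyl side and away from the CH2–CH2 edge of ring A (cis-anti-cis tricycle, C13 cis to the acetyl group), and the absolute configuration by the chiral phosphine bound at C11. The step needs the regioselectivity C6 to C5 and C11 to C1, which should be secured because the Michael step is reversible and the alternative closure would join the two fully substituted carbons C1 and C6; reaction through the lactone CH2 is disfavoured because the phosphonium-stabilised ylide is the more acidic site.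

**Step 6**
Reactants: 10 tricyclic acetyl keto butenolide
Product: 11 saturated tricyclic acetyl keto lactone
Conditions: H2 (3 atm), Pd/C, EtOAc, rt
Reagents that add atoms: none
Why: Heterogeneous hydrogenation of the conjugated trisubstituted alkene; C7 should take hydrogen on the face of the C6 methyl group because only the cis-fused γ-lactone is unstrained, and C7 stays epimerisable α to the lactone carbonyl if any trans isomer forms.

**Step 7**
Reactants: 11 saturated tricyclic acetyl keto lactone
Product: 13 silyl ether of the tricyclic triketone, via hydroxy triketone 12 (not isolated)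
Conditions: LiN(SiMe3)2 (2.5 equiv), THF, −78 → 0 °C; then TBSCl (1.2 equiv), 0 °C → rt; aq. NH4Cl
Reagents that add atoms: tert-butyldimethylsilyl chloride, CC(C)(C)[Si](C)(C)Cl
Why: Intramolecular Claisen condensation: the enolate of the methyl ketone (C9) attacks the lactone carbonyl C8 held cis on ring B (6-exo-trig acyl substitution), which closes ring C with the 1,3-diketone enolate as thermodynamic sink and releases the C13 alkoxide, silylated in the same flask.

**Step 8**
Reactants: 13 silyl ether of the tricyclic triketone
Product: 14 methoxymethylidene diketone (E/Z mixture)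
Conditions: MeOCH2PPh3Cl (4 equiv), KN(SiMe3)2 (3.8 equiv), THF, 0 °C → rt; pH 7 buffer
Reagents that add atoms: (methoxymethyl)triphenylphosphonium chloride, COC[P+](c1ccccc1)(c1ccccc1)c1ccccc1.[Cl-]
Why: Wittig methoxymethylenation of the only free ketone (C2) adds C12; the first equivalent of ylide deprotonates the 1,3-diketone, whose enolate is inert to the ylide.

**Step 9**
Reactants: 14 methoxymethylidene diketone
Product: 15 C8 enol triflate
Conditions: NaH, THF, 0 °C; PhNTf2, 0 °C → rt
Reagents that add atoms: N-phenylbis(trifluoromethanesulfonimide), O=S(=O)(N(c1ccccc1)S(=O)(=O)C(F)(F)F)C(F)(F)F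
Why: O-sulfonylation of the diketonate: the oxygen on C8 lies next to the bridgehead C7–H, whereas the oxygen on C10 is flanked by the quaternary C1 and the methoxymethylidene group on C2, so the vinylogous acyl triflate should form at C8.

**Step 10**
Reactants: 15 C8 enol triflate
Product: 16 4-methoxybenzyl enone ester
Conditions: Pd(OAc)2 (5 mol%), 1,3-bis(diphenylphosphino)propane, CO (1 atm), 4-methoxybenzyl alcohol, Et3N, DMF, 60 °C
Reagents that add atoms: carbon monoxide, [C-]#[O+]; 4-methoxybenzyl alcohol, COc1ccc(CO)cc1
Why: Palladium-catalysed alkoxycarbonylation of a vinyl triflate (oxidative addition, CO insertion, alcoholysis) installs C15 as an acid-labile ester.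

**Step 11**
Reactants: 16 4-methoxybenzyl enone ester
Product: 17 C10 allylic alcohol
Conditions: NaBH4, CeCl3·7H2O, MeOH/THF, −78 °C
Reagents that add atoms: none
Why: Luche 1,2-reduction: hydride should attack C10 from the face of the one-carbon bridge C11, away from the C5–C6 bridge with its endo hydrogen and endo CH2OTBS group, which places the hydroxyl on the side of the C5–C6 bridge as in the target.

**Step 12**
Reactants: 18 7-bromoheptan-1-ol
Product: 19 (7-bromoheptoxy)(tert-butyl)dimethylsilane
Conditions: TBSCl, imidazole, CH2Cl2, rt
Reagents that add atoms: tert-butyldimethylsilyl chloride, CC(C)(C)[Si](C)(C)Cl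
Why: Standard silylation of a primary alcohol masks the later ω-hydroxyl group.

**Step 13**
Reactants: 19 (7-bromoheptoxy)(tert-butyl)dimethylsilane
Product: 20 [7-(tert-butyldimethylsilyloxy)heptyl]triphenylphosphonium bromide
Conditions: PPh3, MeCN, reflux
Reagents that add atoms: triphenylphosphine, c1ccc(cc1)P(c1ccccc1)c1ccccc1
Why: SN2 quaternisation of triphenylphosphine by the primary bromide gives the Wittig salt.

**Step 14**
Reactants: 20 [7-(tert-butyldimethylsilyloxy)heptyl]triphenylphosphonium bromide; 21 methyl 9-oxononanoate
Product: 22 methyl (9Z)-16-(tert-butyldimethylsilyloxy)hexadec-9-enoate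
Conditions: NaN(SiMe3)2, THF, −78 °C; then 21, −78 °C → rt
Reagents that add atoms: none
Why: Wittig reaction of a non-stabilised ylide under lithium-free conditions should give the (Z)-alkene through the kinetically favoured cis-oxaphosphetane.

**Step 15**
Reactants: 22 methyl (9Z)-16-(tert-butyldimethylsilyloxy)hexadec-9-enoate
Product: 23 (9Z)-16-(tert-butyldimethylsilyloxy)hexadec-9-enoic acid
Conditions: LiOH, THF/MeOH/H2O, rt; dilute HCl to pH 4
Reagents that add atoms: lithium hydroxide, [Li+].[OH-]
Why: Saponification of the methyl ester, which the primary silyl ether and the (Z)-alkene tolerate.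

**Step 16**
Reactants: 17 C10 allylic alcohol; 23 (9Z)-16-(tert-butyldimethylsilyloxy)hexadec-9-enoic acid
Product: 24 protected target ester
Conditions: 2,4,6-trichlorobenzoyl chloride, Et3N, THF, rt; then 17, DMAP, toluene, rt → 50 °C
Reagents that add atoms: none
Why: Yamaguchi esterification through the mixed anhydride and DMAP acyl transfer suits the hindered secondary alcohol and retains the configuration at C10.

**Step 17**
Reactants: 24 protected target ester
Product: 25 target CNP0148862.2
Conditions: TFA/H2O/CH2Cl2 (5:1:10), 0 °C → rt
Reagents that add atoms: water, O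
Why: Aqueous acid hydrolyses the enol ether to the aldehyde and cleaves both silyl ethers and the 4-methoxybenzyl ester; C2 should equilibrate through the enol to the more stable epimer with the formyl group syn to the C11 bridge and anti to the acyloxy-bearing C10, and because C10 is already acylated the other epimer cannot be trapped as a lactol.

**Compound list**

1 | methyl acrylate | C=CC(=O)OC | starting material
2 | methyl pyruvate | CC(=O)C(=O)OC | starting material
3 | dimethyl 2-hydroxy-2-methyl-3-methylidenebutanedioate (racemic) | COC(=O)C(C)(O)C(=C)C(=O)OC | intermediate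
4 | methyl 2-(1,2-dihydroxypropan-2-yl)prop-2-enoate (racemic) | OCC(C)(O)C(=C)C(=O)OC | intermediate (not isolated)
5 | 4-hydroxy-4-methyl-3-methylideneoxolan-2-one (racemic) | CC1(O)COC(=O)C1=C | intermediate
6 | tert-butyl (3-methyl-4-methylidene-5-oxooxolan-3-yl) carbonate (racemic) | CC1(OC(=O)OC(C)(C)C)COC(=O)C1=C | intermediate
7 | 2-acetylcyclopentan-1-one | CC(=O)C1CCCC1=O | starting material
8 | 2-acetyl-2-(phenylselanyl)cyclopentan-1-one | CC(=O)C1([Se]c2ccccc2)CCCC1=O | intermediate (not isolated)
9 | 2-acetylcyclopent-2-en-1-one | CC(=O)C1=CCCC1=O | intermediate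
10 | tricyclic acetyl keto butenolide: ring A cyclopentanone (C2=O) cis-fused to ring B cyclopentene (C7=C11); acetyl on C1; methyl on C6; lactone C6–C13H2–O–C8(=O)–C7; C13 cis to acetyl and to H5 | C[C@@]1(COC2=O)C2=C[C@@]3(C(C)=O)C(=O)CC[C@@H]13 | intermediate
11 | saturated tricyclic acetyl keto lactone: as 10 with C7–H cis to the C6 methyl group (cis-fused γ-lactone) and C11H2 | C[C@@]1(COC2=O)[C@H]2C[C@@]3(C(C)=O)C(=O)CC[C@@H]13 | intermediate
12 | hydroxy triketone: ring C closed (C8 and C10 ketones, C9H2), free C13–OH, C2 ketone | C[C@@]1(CO)[C@H]2C[C@@]3(C(=O)CC2=O)C(=O)CC[C@@H]13 | intermediate (not isolated)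
13 | tert-butyldimethylsilyl ether of 12 | C[C@@]1(CO[Si](C)(C)C(C)(C)C)[C@H]2C[C@@]3(C(=O)CC2=O)C(=O)CC[C@@H]13 | intermediate
14 | C2 methoxymethylidene derivative of 13 (E/Z mixture) | C[C@@]1(CO[Si](C)(C)C(C)(C)C)[C@H]2C[C@@]3(C(=O)CC2=O)C(=COC)CC[C@@H]13 | intermediate
15 | C8 enol trifluoromethanesulfonate of 14 (C8=C9, C10 ketone) | C[C@@]1(CO[Si](C)(C)C(C)(C)C)[C@H]2C[C@@]3(C(=O)C=C2OS(=O)(=O)C(F)(F)F)C(=COC)CC[C@@H]13 | intermediate
16 | 4-methoxybenzyl ester (C15 on C8, C8=C9, C10 ketone) | C[C@@]1(CO[Si](C)(C)C(C)(C)C)[C@H]2C[C@@]3(C(=O)C=C2C(=O)OCc4ccc(OC)cc4)C(=COC)CC[C@@H]13 | intermediate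
17 | C10 alcohol of 16 (hydroxyl on the side of the C5–C6 bridge) | C[C@@]1(CO[Si](C)(C)C(C)(C)C)[C@H]2C[C@@]3([C@@H](O)C=C2C(=O)OCc4ccc(OC)cc4)C(=COC)CC[C@@H]13 | intermediate
18 | 7-bromoheptan-1-ol | OCCCCCCCBr | starting material
19 | (7-bromoheptoxy)(tert-butyl)dimethylsilane | CC(C)(C)[Si](C)(C)OCCCCCCCBr | intermediate
20 | [7-(tert-butyldimethylsilyloxy)heptyl]triphenylphosphonium bromide | CC(C)(C)[Si](C)(C)OCCCCCCC[P+](c1ccccc1)(c1ccccc1)c1ccccc1.[Br-] | intermediate
21 | methyl 9-oxononanoate | COC(=O)CCCCCCCC=O | starting material
22 | methyl (9Z)-16-(tert-butyldimethylsilyloxy)hexadec-9-enoate | COC(=O)CCCCCCC/C=C\CCCCCCO[Si](C)(C)C(C)(C)C | intermediate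
23 | (9Z)-16-(tert-butyldimethylsilyloxy)hexadec-9-enoic acid | OC(=O)CCCCCCC/C=C\CCCCCCO[Si](C)(C)C(C)(C)C | intermediate
24 | C10 ester of 17 with 23 (fully protected target) | C[C@@]1(CO[Si](C)(C)C(C)(C)C)[C@H]2C[C@@]3([C@@H](OC(=O)CCCCCCC/C=C\CCCCCCO[Si](C)(C)C(C)(C)C)C=C2C(=O)OCc4ccc(OC)cc4)C(=COC)CC[C@@H]13 | intermediate
25 | CNP0148862.2 | C[C@@]1(CO)[C@H]2C[C@@]3([C@@H](OC(=O)CCCCCCC/C=C\CCCCCCO)C=C2C(=O)O)[C@@H](C=O)CC[C@@H]13 | target

**Totals**

Total step count: 17. Longest linear sequence: 12 steps (steps 1, 2, 3, 5, 6, 7, 8, 9, 10, 11, 16, 17).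

**Steps most likely to fail**

Step 5. The acyl enone 9 may tautomerise or dimerise under the basic ylide conditions faster than it is annulated, and the ylide may react first through its phosphorus-bearing carbon or discriminate poorly between the enone faces. The fallback uses known chemistry, a Lewis-acid-mediated Danheiser [3+2] annulation in place of phosphine catalysis, and sets out from 9. Compound 9 and the separately prepared, enantioenriched allenylsilane tert-butyldimethyl{[2-methyl-4-(trimethylsilyl)buta-2,3-dien-1-yl]oxy}silane F1 (TiCl4, CH2Cl2, −78 °C) should give the trimethylsilyl cyclopentene F2 by conjugate addition through the allene terminus, 1,2-silyl shift and closure by the titanium enolate. The same two ring B bonds are formed, and the axial chirality of F1 is passed on to C6, C5 and C1. Ipso-iododesilylation (ICl, CH2Cl2, −78 °C) would give the vinyl iodide F3, and HF·pyridine the iodo alcohol F4. Carbonylative lactonisation (Pd(PPh3)4, CO, Et3N, THF) would then bring the route back at 10.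

Step 11. Hydride may be delivered to the other face of the C10 carbonyl group. The fallback sets out from 16: if the reduction gives mainly the C10-epimeric alcohol F5, this is esterified with acid 23 under Mitsunobu conditions (PPh3, diisopropyl azodicarboxylate, toluene). The SN2 inversion at C10 should give 24, where the route is rejoined and step 16 is no longer needed.

Step 17. Equilibration at C2 under acid may be incomplete, so that the kinetically protonated epimer persists, or the long acid exposure may damage the allylic ester. The fallback sets out from 24 and separates unmasking, epimerisation and deprotection. Mild hydrolysis of the enol ether alone (pyridinium p-toluenesulfonate, acetone/H2O, rt) should give the protected aldehyde F6. Catalytic DBU in CH2Cl2 then equilibrates F6 at C2 under base on a substrate without free hydroxyl or carboxyl groups. A short treatment with TFA/H2O/CH2Cl2 at 0 °C removes the silyl ethers and the 4-methoxybenzyl ester to give 25.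

**Further compounds**

F1 | step 5 | tert-butyldimethyl{[2-methyl-4-(trimethylsilyl)buta-2,3-dien-1-yl]oxy}silane (enantioenriched, axial configuration matched to 10) | C[Si](C)(C)C=C=C(C)CO[Si](C)(C)C(C)(C)C
F2 | step 5 | trimethylsilyl cyclopentene: ring A/ring B bicycle with C7–SiMe3, C7=C11, C13–OTBS, acetyl on C1, C2 ketone | C[C@@]1(CO[Si](C)(C)C(C)(C)C)C([Si](C)(C)C)=C[C@@]2(C(C)=O)C(=O)CC[C@@H]12
F3 | step 5 | vinyl iodide (C7–I) derived from F2 | C[C@@]1(CO[Si](C)(C)C(C)(C)C)C(I)=C[C@@]2(C(C)=O)C(=O)CC[C@@H]12
F4 | step 5 | iodo alcohol (C7–I, free C13–OH) | C[C@@]1(CO)C(I)=C[C@@]2(C(C)=O)C(=O)CC[C@@H]12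
F5 | step 11 | C10 epimer of 17 | C[C@@]1(CO[Si](C)(C)C(C)(C)C)[C@H]2C[C@@]3([C@H](O)C=C2C(=O)OCc4ccc(OC)cc4)C(=COC)CC[C@@H]13
F6 | step 17 | protected aldehyde (C2–CHO, both silyl ethers and the 4-methoxybenzyl ester intact) | C[C@@]1(CO[Si](C)(C)C(C)(C)C)[C@H]2C[C@@]3([C@@H](OC(=O)CCCCCCC/C=C\CCCCCCO[Si](C)(C)C(C)(C)C)C=C2C(=O)OCc4ccc(OC)cc4)[C@@H](C=O)CC[C@@H]13
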